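Ring C (O1, C2, C3, C4, C4a, C8a) is not closed as a pyranone; it is grown from the furanone ring of a 2-phenylbenzofuran-3-one. Diiodomethane supplies C3 and SmI2 folds it onto the ketone, giving a racemic cyclopropa[b]benzofuranol. In the key step photoredox O–H activation breaks the bond shared by the three- and five-membered rings, so the five-ring becomes ring C. The step exploits that C2 is both benzylic and bound to O1: both enantiomers funnel into one planar C2 radical, and a chiral thiol delivers hydrogen to one face to set 2S. C8 is then iodinated and benzylated (Negishi); C6, the last free A-ring carbon, traps an o-quinone methide.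

Key step: step 5

Assumption: flavanone numbering (O1, C2 … C8a) is used from compound 7 onward; racemates are written without stereo labels; the sense of induction of the peptide thiol must be fixed by experiment, both mirror-image peptides being equally accessible, and the one that delivers H to the Re face of C2 is meant.

Step 1
Reactants: 1 3,5-bis(benzyloxy)phenol; 2 (±)-α-bromophenylacetic acid
Product: 3 (±)-2-[3,5-bis(benzyloxy)phenoxy]-2-phenylacetic acid
Conditions: NaH (2.2 equiv), DMF, 0 °C → rt; 1 M HCl work-up
Reagents that add atoms: none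
Why: Williamson ether synthesis (SN2): the sodium phenoxide displaces the activated benzylic α-bromide of the sodium carboxylate, and the racemic centre is irrelevant because it is planarised in step 5.

Step 2
Reactants: 3 (±)-2-[3,5-bis(benzyloxy)phenoxy]-2-phenylacetic acid
Product: 5 (±)-4,6-bis(benzyloxy)-2-phenylbenzofuran-3(2H)-one, via mixed trifluoroacetic anhydride 4 (not isolated)
Conditions: (CF3CO)2O (1.5 equiv), CH2Cl2, 0 °C → rt, Ar; aq NaHCO3 work-up; used at once (air-sensitive enol)
Reagents that add atoms: none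
Why: Intramolecular Friedel–Crafts acylation through 4: the phloroglucinol-type ring should react without a metal Lewis acid (benzyl ethers survive), the tether allows only attack ortho to the aryloxy oxygen (five-membered ring), and the two ortho positions are equivalent.

Step 3
Reactants: 5 (±)-4,6-bis(benzyloxy)-2-phenylbenzofuran-3(2H)-one
Product: 6 (±)-4,6-bis(benzyloxy)-2-(iodomethyl)-2-phenylbenzofuran-3(2H)-one
Conditions: NaH (1.1 equiv), CH2I2 (5 equiv), THF–DMPU, 0 °C → rt, Ar, dark
Reagents that add atoms: diiodomethane, ICI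
Why: Enolate C-alkylation, the standard entry to Dowd–Beckwith-type α-halomethyl ketones: the soft 2-aryl enolate should react at C2, O-alkylation is hindered by the flanking 4-benzyloxy group, and the neopentyl iodide formed cannot react a second time.

Step 4
Reactants: 6 (±)-4,6-bis(benzyloxy)-2-(iodomethyl)-2-phenylbenzofuran-3(2H)-one
Product: 7 (±)-4,6-bis(benzyloxy)-1a-phenyl-1,1a-dihydro-6bH-cyclopropa[b]benzofuran-6b-ol
Conditions: SmI2 (2.2 equiv, 0.1 M), THF, −78 → −40 °C; pH 7 phosphate buffer; rapid chromatography on buffered silica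
Reagents that add atoms: none
Why: Samarium Barbier-type 3-exo cyclisation of a β-iodo ketone to a cyclopropanol: the ring C2–O1 bond lies in the nodal plane of the ketyl and should not be expelled, the fusion can only be cis, and low temperature with a neutral quench should keep the samarium cyclopropoxide closed.

Step 5
Reactants: 7 (±)-4,6-bis(benzyloxy)-1a-phenyl-1,1a-dihydro-6bH-cyclopropa[b]benzofuran-6b-ol
Product: 9 (S)-5,7-bis(benzyloxy)-2-phenylchroman-4-one, via flavanon-2-yl radical 8 (not isolated)
Conditions: [Ir(dF(CF3)ppy)2(5,5'-dCF3bpy)]PF6 (2 mol %), β-turn peptide thiol Boc-Cys-Pro-Aib-Phe-NMe2 (L,D,–,L series or its mirror image, 10 mol %), 2,4,6-collidine (1 equiv), PhCF3–CH2Cl2, blue LEDs, −20 °C, Ar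
Reagents that add atoms: none
Why: Proposed new method: the excited Ir(III) complex oxidises the trialkoxyarene next to the carbinol, collidine takes the O–H proton (PCET), and the cyclopropyloxy radical undergoes β-scission of the C2–C4 bond shared by the three- and five-membered rings, so the 2-oxabicyclo[3.1.0]hexane core becomes six-membered ring C with the C4 ketone and a C2 radical (8). The closest known reaction types are the photoredox/PCET ring-opening isomerisation of cyclic aryl carbinols with a thiol H-donor, the Fe(III)- or Mn(III)-mediated ring expansion of bicyclic cyclopropanols, and enantioselective H-atom transfer from cysteine-peptide or sugar thiols to prochiral radicals; their combination on a cyclopropanol has not been shown. No ring is closed by bond formation: the six-membered ring arises purely by cleavage of the zero-atom bridge (one-carbon expansion, 5 → 6), and the only new bond is C2–H. The single new stereocentre C2 is catalyst-controlled: the peptide N–H groups should bind C4=O and hold the Cys S–H over the Re face of the planar radical, so both enantiomers of 7 converge on (2S)-9, while Ir(II) reduces the thiyl radical and collidinium reprotonates the thiolate, which makes the step a redox-neutral isomerisation. The step needs scission of C2–C4 rather than C3–C4, which is secured because the C2 radical is benzylic and α-oxygenated whereas the alternative is primary and can re-close reversibly. It also needs H transfer only from the catalyst, which is secured because no other good H-donor is present, the acyl-deactivated arene of 9 is no longer oxidised, and the weak base leaves the base-labile flavanone centre untouched.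

Step 6
Reactants: 9 (S)-5,7-bis(benzyloxy)-2-phenylchroman-4-one
Product: 10 (S)-5,7-bis(benzyloxy)-8-iodo-2-phenylchroman-4-one
Conditions: NIS (1.05 equiv), TFA (20 mol %), MeCN, 0 °C → rt, dark
Reagents that add atoms: N-iodosuccinimide, O=C1CCC(=O)N1I
Why: Electrophilic aromatic iodination: C6 is shielded by the 5-O-benzyl group, which the peri C4=O forces to point toward C6, whereas C8 is flanked by the tied-back ring oxygen O1 (the preference known for 5,7-dialkoxyflavonoids), and the acidic medium does not touch C2.

Step 7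
Reactants: 11 1-(benzyloxy)-2-(chloromethyl)benzene; 12 [4-(benzyloxy)-3-formylphenyl]boronic acid
Product: 13 2-(benzyloxy)-5-[2-(benzyloxy)benzyl]benzaldehyde
Conditions: Pd(OAc)2 (2 mol %), SPhos (4 mol %), K3PO4 (2 equiv), toluene–H2O, 80 °C
Reagents that add atoms: none
Why: sp3–sp2 Suzuki–Miyaura coupling of a benzylic chloride with an arylboronic acid, which tolerates the aldehyde and fixes the attachment para to the oxygen by the choice of boronic acid.

Step 8
Reactants: 13 2-(benzyloxy)-5-[2-(benzyloxy)benzyl]benzaldehyde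
Product: 14 {2-(benzyloxy)-5-[2-(benzyloxy)benzyl]phenyl}methanol
Conditions: NaBH4, THF–MeOH, 0 °C
Reagents that add atoms: none
Why: Borohydride reduction of the only carbonyl group present.

Step 9
Reactants: 14 {2-(benzyloxy)-5-[2-(benzyloxy)benzyl]phenyl}methanol
Product: 15 1-(benzyloxy)-4-[2-(benzyloxy)benzyl]-2-(chloromethyl)benzene
Conditions: SOCl2 (1.2 equiv), CH2Cl2, 0 °C; used without storage
Reagents that add atoms: thionyl chloride, O=S(Cl)Cl
Why: Deoxychlorination of a benzylic alcohol via its chlorosulfite; the chloride is chosen because benzylic chlorides insert zinc with little Wurtz coupling.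

Step 10
Reactants: 15 1-(benzyloxy)-4-[2-(benzyloxy)benzyl]-2-(chloromethyl)benzene; 10 (S)-5,7-bis(benzyloxy)-8-iodo-2-phenylchroman-4-one
Product: 17 (S)-5,7-bis(benzyloxy)-8-{2-(benzyloxy)-5-[2-(benzyloxy)benzyl]benzyl}-2-phenylchroman-4-one, via benzylic zinc chloride 16 (not isolated)
Conditions: (i) Zn dust, LiCl, THF, 25 °C; (ii) 10, Pd(OAc)2 (2 mol %), SPhos (4 mol %), THF, 25 → 40 °C
Reagents that add atoms: none
Why: LiCl-assisted zinc insertion followed by Negishi coupling: the bulky biarylphosphine handles the di-ortho-substituted iodide, and the benzylic zinc reagent is too weakly basic to enolise or add to the hindered ketone, so C2 is preserved.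

Step 11
Reactants: 17 (S)-5,7-bis(benzyloxy)-8-{2-(benzyloxy)-5-[2-(benzyloxy)benzyl]benzyl}-2-phenylchroman-4-one
Product: 18 (S)-5,7-dihydroxy-8-[2-hydroxy-5-(2-hydroxybenzyl)benzyl]-2-phenylchroman-4-one
Conditions: H2 (1 atm), 10 % Pd/C, EtOAc–MeOH, rt, stopped at full debenzylation
Reagents that add atoms: none
Why: Catalytic hydrogenolysis of four aryl benzyl ethers, which is faster than cleavage of the cyclic C2–O1 bond or reduction of the electron-rich aryl ketone, under neutral conditions that leave C2 intact.

Step 12
Reactants: 18 (S)-5,7-dihydroxy-8-[2-hydroxy-5-(2-hydroxybenzyl)benzyl]-2-phenylchroman-4-one; 19 2-hydroxybenzyl alcohol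
Product: 21 isouvarinol, via o-quinone methide 20 (not isolated)
Conditions: ZnCl2 (2 equiv), 1,4-dioxane, 80 °C, slow addition of 19 (1.1 equiv)
Reagents that add atoms: none
Why: Lewis-acid dehydration of 19 to o-quinone methide 20 and Friedel–Crafts-type conjugate C-alkylation: C6, between two hydroxyl groups, is the only free A-ring carbon and is far more nucleophilic than the monophenol rings, and the non-basic medium avoids retro-oxa-Michael opening at C2.

Compound list
1 | 3,5-bis(benzyloxy)phenol | Oc1cc(OCc2ccccc2)cc(OCc2ccccc2)c1 | starting material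
2 | (±)-α-bromophenylacetic acid | OC(=O)C(Br)c1ccccc1 | starting material
3 | (±)-2-[3,5-bis(benzyloxy)phenoxy]-2-phenylacetic acid | OC(=O)C(Oc1cc(OCc2ccccc2)cc(OCc2ccccc2)c1)c1ccccc1 | intermediate
4 | mixed anhydride of 3 with trifluoroacetic acid | O=C(OC(=O)C(F)(F)F)C(Oc1cc(OCc2ccccc2)cc(OCc2ccccc2)c1)c1ccccc1 | intermediate (not isolated)
5 | (±)-4,6-bis(benzyloxy)-2-phenylbenzofuran-3(2H)-one | O=C1C(c2ccccc2)Oc2cc(OCc3ccccc3)cc(OCc3ccccc3)c21 | intermediate
6 | (±)-4,6-bis(benzyloxy)-2-(iodomethyl)-2-phenylbenzofuran-3(2H)-one | O=C1C(CI)(c2ccccc2)Oc2cc(OCc3ccccc3)cc(OCc3ccccc3)c21 | intermediate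
7 | (±)-4,6-bis(benzyloxy)-1a-phenyl-1,1a-dihydro-6bH-cyclopropa[b]benzofuran-6b-ol (racemic; cis fusion is the only possible one) | OC12CC1(c1ccccc1)Oc1cc(OCc3ccccc3)cc(OCc3ccccc3)c12 | intermediate
8 | 5,7-bis(benzyloxy)-4-oxo-2-phenylchroman-2-yl radical | O=C1C[C](c2ccccc2)Oc2cc(OCc3ccccc3)cc(OCc3ccccc3)c21 | intermediate (not isolated)
9 | (S)-5,7-bis(benzyloxy)-2-phenylchroman-4-one | O=C1C[C@@H](c2ccccc2)Oc2cc(OCc3ccccc3)cc(OCc3ccccc3)c21 | intermediate
10 | (S)-5,7-bis(benzyloxy)-8-iodo-2-phenylchroman-4-one | O=C1C[C@@H](c2ccccc2)Oc2c(I)c(OCc3ccccc3)cc(OCc3ccccc3)c21 | intermediate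
11 | 1-(benzyloxy)-2-(chloromethyl)benzene | ClCc1ccccc1OCc1ccccc1 | starting material
12 | [4-(benzyloxy)-3-formylphenyl]boronic acid | O=Cc1cc(B(O)O)ccc1OCc1ccccc1 | starting material
13 | 2-(benzyloxy)-5-[2-(benzyloxy)benzyl]benzaldehyde | O=Cc1cc(Cc2ccccc2OCc2ccccc2)ccc1OCc1ccccc1 | intermediate
14 | {2-(benzyloxy)-5-[2-(benzyloxy)benzyl]phenyl}methanol | OCc1cc(Cc2ccccc2OCc2ccccc2)ccc1OCc1ccccc1 | intermediate
15 | 1-(benzyloxy)-4-[2-(benzyloxy)benzyl]-2-(chloromethyl)benzene | ClCc1cc(Cc2ccccc2OCc2ccccc2)ccc1OCc1ccccc1 | intermediate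
16 | {2-(benzyloxy)-5-[2-(benzyloxy)benzyl]benzyl}zinc chloride | Cl[Zn]Cc1cc(Cc2ccccc2OCc2ccccc2)ccc1OCc1ccccc1 | intermediate (not isolated)
17 | (S)-5,7-bis(benzyloxy)-8-{2-(benzyloxy)-5-[2-(benzyloxy)benzyl]benzyl}-2-phenylchroman-4-one | O=C1C[C@@H](c2ccccc2)Oc2c(Cc3cc(Cc4ccccc4OCc4ccccc4)ccc3OCc3ccccc3)c(OCc3ccccc3)cc(OCc3ccccc3)c21 | intermediate
18 | (S)-5,7-dihydroxy-8-[2-hydroxy-5-(2-hydroxybenzyl)benzyl]-2-phenylchroman-4-one | O=C1C[C@@H](c2ccccc2)Oc2c(Cc3cc(Cc4ccccc4O)ccc3O)c(O)cc(O)c21 | intermediate
19 | 2-hydroxybenzyl alcohol | OCc1ccccc1O | starting material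
20 | o-quinone methide (6-methylidenecyclohexa-2,4-dien-1-one) | C=C1C=CC=CC1=O | intermediate (not isolated)
21 | isouvarinol, (S)-5,7-dihydroxy-6-(2-hydroxybenzyl)-8-[2-hydroxy-5-(2-hydroxybenzyl)benzyl]-2-phenylchroman-4-one | O=C1C[C@@H](c2ccccc2)Oc2c(Cc3cc(Cc4ccccc4O)ccc3O)c(O)c(Cc3ccccc3O)c(O)c21 | target

Total step count: 12. Longest linear sequence: 9 (steps 1–6, 10, 11, 12).

Steps most likely to fail

1. Step 5 (Proposed new method). Facial selectivity of the H-atom transfer may be poor. The C2 radical may also be over-oxidised instead of receiving hydrogen. The fallback uses known chemistry, keeps the ring expansion, and sets the stereocentre separately. It sets out from 7. Mn(OAc)3/Cu(OAc)2 in AcOH–MeCN opens the cyclopropanol oxidatively; the ring-expanded C2 radical is oxidised and loses a proton from C3 to give 5,7-bis(benzyloxy)-2-phenyl-4H-chromen-4-one F1. Copper hydride-catalysed asymmetric conjugate reduction, established for chromones, then returns to the route at 9. Conditions: Cu(OAc)2, the DTBM-SEGPHOS antipode that gives 2S, (EtO)2MeSiH, t-BuOH, toluene.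

2. Step 4. The ketyl may reductively cleave the α-aryloxy C2–O1 bond. The samarium cyclopropoxide may also open early to racemic flavanone, which would dilute the enantiopurity reached in step 5 if it were carried along. The fallback replaces reductive cyclisation by carbenoid cyclopropanation and sets out from 5, bypassing 6. TBSOTf/Et3N in CH2Cl2 gives the aromatic silyl enol ether 4,6-bis(benzyloxy)-3-[(tert-butyldimethylsilyl)oxy]-2-phenylbenzofuran F2. Dearomative Simmons–Smith cyclopropanation of its C2=C3 bond (Et2Zn, CH2I2, CF3CO2H, CH2Cl2) gives the silyloxycyclopropane F3. Et3N·3HF in THF at 0 °C removes the silyl group and returns to the route at 7.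

3. Step 12. Site selectivity may be lost through alkylation of the pendant phenol rings or self-condensation of the quinone methide. Lewis-acid-induced opening of ring C at elevated temperature may also erode configuration at C2. The fallback replaces quinone methide chemistry by cross-coupling on the protected series and sets out from 17. NIS/TFA iodinates the only free A-ring position to give the 6-iodide F4. Negishi coupling with 2-(benzyloxy)benzylzinc chloride F5 (from 11, Zn, LiCl, THF), using Pd(OAc)2/SPhos, gives penta-O-benzylisouvarinol F6. Hydrogenolysis (H2, Pd/C, EtOAc–MeOH) returns to the route at 21.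

Further compounds
F1 | step 5 | 5,7-bis(benzyloxy)-2-phenyl-4H-chromen-4-one | O=c1cc(-c2ccccc2)oc2cc(OCc3ccccc3)cc(OCc3ccccc3)c12
F2 | step 4 | 4,6-bis(benzyloxy)-3-[(tert-butyldimethylsilyl)oxy]-2-phenylbenzofuran | CC(C)(C)[Si](C)(C)Oc1c(-c2ccccc2)oc2cc(OCc3ccccc3)cc(OCc3ccccc3)c12
F3 | step 4 | (±)-4,6-bis(benzyloxy)-6b-[(tert-butyldimethylsilyl)oxy]-1a-phenyl-1a,6b-dihydro-1H-cyclopropa[b]benzofuran | CC(C)(C)[Si](C)(C)OC12CC1(c1ccccc1)Oc1cc(OCc3ccccc3)cc(OCc3ccccc3)c12
F4 | step 12 | (S)-5,7-bis(benzyloxy)-8-{2-(benzyloxy)-5-[2-(benzyloxy)benzyl]benzyl}-6-iodo-2-phenylchroman-4-one | O=C1C[C@@H](c2ccccc2)Oc2c(Cc3cc(Cc4ccccc4OCc4ccccc4)ccc3OCc3ccccc3)c(OCc3ccccc3)c(I)c(OCc3ccccc3)c21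
F5 | step 12 | 2-(benzyloxy)benzylzinc chloride | Cl[Zn]Cc1ccccc1OCc1ccccc1
F6 | step 12 | penta-O-benzylisouvarinol | O=C1C[C@@H](c2ccccc2)Oc2c(Cc3cc(Cc4ccccc4OCc4ccccc4)ccc3OCc3ccccc3)c(OCc3ccccc3)c(Cc3ccccc3OCc3ccccc3)c(OCc3ccccc3)c21
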